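## Structural features

The target is a labdane: a trans-fused decalin (ring A = C1–C5 and C10, ring B = C5–C10) with a saturated side chain C11–C16 on C9 that ends in a methyl ester at C15. Labdane numbering is used throughout. Five of the six stereocentres are contiguous in ring B (C5, C6, C8, C9, C10), two of them fully substituted (C8, C10). The sixth, C13 (S), lies three bonds from the ring and cannot be controlled from it. C6 bears an axial (β) acetoxy group on the face that also carries the axial methyl groups on C4, C10 and C8. C8 bears an equatorial (α) tertiary hydroxyl with its methyl (C17) axial, so the two oxygens are 1,3-anti. Fragile points are the methyl ester, the secondary acetate beside a free tertiary alcohol, and, at the ketone oxidation level, a β-oxygenated C6 ketone that can eliminate or cleave by retro-aldol reaction. The real difficulty is the congested C4–C5–C10–C9 array (quaternary C10 between the gem-dimethyl carbon and a tertiary centre) combined with oxygenation on two hindered positions of ring B. The key step exploits the C6–C7–C8 triad: a C6 carbonyl and a methyl-bearing tertiary C8–O are what results when a C6 acyl radical adds to C7 of a C7=C8(C17) isopropenyl group on C9 and the C8 radical is capped by oxygen, which closes ring B.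

## Logic of the disconnections

**21 back to 18.** The C8–OH of 21 is traced to the O–O bond of 20, the acetate C–O bond to the free C6 alcohol of 19, and the C6–H bond to the C6 carbonyl of 18. No carbon–carbon bond is cut; the purpose is to reach the β-oxy ketone from which the skeleton can be opened. C8 stays masked as the peroxide while C6 is reduced and acylated, so no tertiary alcohol competes in the acylation and no β-hydroxy ketone is ever handled. The forward steps must deliver hydride to the α face of C6 and must finally break O–O without touching C8–O.

**18 back to 17 and 3.** The C6–C7 bond and the C8–O bond are cut together. A β-oxy ketone is the retron of an acyl radical adding to an alkene with oxygen capture, so ring B and the C8 stereocentre disappear in one move. The forward step needs 6-endo regiochemistry, α-face capture at C8, ring closure faster than loss of CO, and C5, C9, C10 already correct with the formyl group and the C9 branch trans on ring A.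

**17 back to 16 and 13.** The ester C–O bond is removed first (methylation of an acid). Then C9–C10 is cut with reconnection of C6–C7, the reverse of an oxy-Cope shift; the C6–C7 bond sacrificed in that shift is the one that step 11 makes again. Two adjacent stereocentres (quaternary C10, tertiary C9) are exchanged for one carbinol centre at C6 and an (E)-alkene, and ring A becomes the flat trimethylcyclohexenyl unit. The forward step needs a chair transition state, a carboxyl group that is inert to strong base (hence the carboxylate, not the ester), and protonation at C5 from the α face.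

**13 back to 11, 10 and 9.** The C15 oxygens are taken back to a silyl-protected primary alcohol and the C6–H bond to a ketone. C15 cannot be an ester during the organometallic and strongly basic steps, and reduction of the ketone is the one reagent-controlled stereochemical event of the route. The forward steps need an oxidant that distinguishes a primary alcohol from a very hindered secondary one, and a catalyst that tells the two flanks of the ketone apart.

**9 back to 8, then 5 and 6.** The C6–C7 bond between the carbonyl carbon and the allylic methylene is cut, which gives two fragments of similar size. The allyl nucleophile must react at its unsubstituted terminus and keep its (E)-geometry, because that geometry later becomes the C9 configuration.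

**5 back to 4, 2, 1 and 3.** The C–Cl, allylic C–O and O–Si bonds are removed in turn. The chain maps carbon for carbon onto 1, which supplies C13 from the chiral pool. The forward oxidation must be selective for the (E)-methyl group of the trisubstituted alkene.

## Other disconnections considered

**Alternative 1:** The cut goes through C5–C10 and C8–C9, opening both rings to the acyclic trienal A2. In A2 the (E)-enal C9=C10 is the dienophile and the 2-silyloxydiene C5=C6–C7=C8 is tethered to it through C1–C4. Forward, a chiral oxazaborolidinium triflimide (an N-protonated, prolinol-derived B-aryl oxazaborolidine with bis(trifluoromethylsulfonyl)imide as counter-ion) would activate the formyl group. A type 1 intramolecular Diels–Alder reaction would then give the trans-fused silyl enol ether aldehyde A1.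
- In favour: C5, C9, C10 and both rings arise in one catalyst-controlled operation, the C6 oxygen arrives as a regiodefined enol ether, and the C11 formyl group is a handle for the side chain.
- Against: the dienophile is β,β-disubstituted and the diene terminus C5 is neopentylic, so the cycloaddition that creates quaternary C10 is of the most hindered kind. The silyl enol ether must survive a strongly acidic catalyst. C8 arrives as a methyl-bearing C–H, so the tertiary C8–O bond still has to be made (for example desaturation to the C7=C8 enone, epoxidation, reductive opening). C12–C16 with the C13 stereocentre must still be attached to C11 and saturated.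
- Comparison: for the carbon stereocentres the alternative is the better plan, since it sets three of them and two rings in one catalytic asymmetric step, whereas the chosen route relays chirality through a carbinol (steps 6 and 9) and closes only ring B in step 11. Its key step is a closed-shell, catalyst-controlled cycloaddition, closer to established practice than the radical step 11; that too is a point in its favour. The chosen plan is better at the C8–O bond, which forms together with the C6 carbonyl and with the full side chain already in place, so only three functional-group steps follow. A1 would need roughly eight more, so overall step economy is expected to favour the chosen plan.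

**Alternative 2:** The cut is the C4–C5 bond of ring A, made on a resorcinol-derived ring B. The precursor is the dearomatised bis(enol ether) A4, whose C10 is a prochiral quaternary carbon carrying the epoxy side chain. Forward, BF3·OEt2 would open the (R)-epoxide at its tertiary carbon C4, one of the two diastereotopic enol ethers would attack through C5 and so fix C10, and aqueous acid would unmask the β-diketone and equilibrate C5, giving the trans-fused hydroxy dione A3.
- In favour: the 1,3-dioxygen pattern at C6 and C8 is recognised directly and comes from an aromatic feedstock. Ring A, the gem-dimethyl group and quaternary C10 are made by a well-understood epoxide-initiated cation–olefin closure, with absolute configuration from an accessible chiral epoxide.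
- Against: A3 carries a C3 hydroxyl that the target lacks, and C9 is a bare methylene to which the whole side chain must be attached with control of C9. The two carbonyls must be told apart. The C17 methyl must add to the C8 carbonyl from the β face, syn to the axial C10 methyl, which is the contra-steric direction. The choice between the two enol ethers rests on a small difference between two chair arrangements.
- Comparison: in cheap materials and in building ring A and C10 by long-established two-electron chemistry the alternative is at least the equal of the chosen plan. The chosen plan is the better match to the target: C8 is created with its methyl axial because radical capture prefers the equatorial C–O bond, C9 and its chain exist before ring B, and no extraneous oxygen must be removed. After A3 a long sequence would remain (deoxygenation, carbonyl differentiation, C9 alkylation, C8 methylation, C6 reduction, acetylation), so the chosen plan is expected to be shorter.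

**Alternative 3:** The cut is C8–C9 of ring B with a shift of unsaturation. The 1,4-diene A5 is traced to the 1,7-enyne A6, whose ring A (C5, C6, C10 set) would come from an asymmetric Diels–Alder reaction. Forward, Pd(OAc)2 with PPh3 in acetic acid would generate a hydridopalladium acetate, add it across the alkyne, insert the C9=C11 alkene (C8–C9 formed) and eliminate a C12 hydrogen. This gives the exocyclic C8=C17 methylene and the C11=C12 (E)-alkene.
- In favour: the step is an isomerisation with full atom economy. The 6β-acetoxy group and C13 are present before ring closure, so no late acylation of a hindered axial alcohol is needed. Only two steps would follow (Markovnikov hydration of C8=C17, hydrogenation of C11=C12), one fewer than after step 11; on this point the alternative is better.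
- Against: six-ring closure from a 1,7-enyne is slower than the five-ring case, and the alkene sits on quaternary C10. C9 must be set relative to C10 in the insertion step. The homopropargylic acetate is a potential leaving group. The C8 oxygen is installed separately with its own facial selectivity, and before the hydrogenation, because the exocyclic alkene is the more accessible one.
- Comparison: the closed-shell organometallic cycle is of a known type, an advantage in predictability over the radical cascade. Structurally the chosen plan sets C9 before ring closure and forms C8–O during it, whereas the alternative must control C9 in the ring-forming step and C8 afterwards. A6 needs an enantioselective ring A synthesis carrying three stereocentres, an alkyne and a chiral side chain, judged longer than the ten steps to 17. Total step counts are therefore expected to be comparable, with the chosen plan slightly shorter.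

Key step: step 11

Assumption: in the chair transition state of step 9 the oxido group is taken to lie pseudo-equatorial, away from the C10 methyl, which makes the (6S) carbinol the required one; if the opposite preference held, the enantiomeric catalyst would be used in step 6.

Step 1
Reactants: 1 (S)-citronellol
Product: 2 tert-butyl{[(3S)-3,7-dimethyloct-6-en-1-yl]oxy}dimethylsilane
Conditions: TBSCl, imidazole, CH2Cl2, 0 °C to rt
Reagents that add atoms: tert-butyldimethylsilyl chloride, CC(C)(C)[Si](C)(C)Cl
Why: Routine silylation of a primary alcohol; the silyl ether masks C15 through the organobarium, hydride and fluoride-free steps that follow, and C13 is untouched.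

Step 2
Reactants: 2 tert-butyl{[(3S)-3,7-dimethyloct-6-en-1-yl]oxy}dimethylsilane; 3 tert-butyl hydroperoxide
Product: 4 (2E,6S)-8-(tert-butyldimethylsilyloxy)-2,6-dimethyloct-2-en-1-ol
Conditions: SeO2 (cat.), salicylic acid (cat.), 3 (3 equiv), CH2Cl2, rt
Reagents that add atoms: selenium dioxide, O=[Se]=O (oxygen carrier, re-oxidised by 3)
Why: Selenium dioxide allylic oxidation (ene reaction then 2,3-sigmatropic shift) attacks the (E)-methyl group of a trisubstituted alkene and so gives the (E)-allylic alcohol; 3 turns selenium over.

Step 3
Reactants: 4 (2E,6S)-8-(tert-butyldimethylsilyloxy)-2,6-dimethyloct-2-en-1-ol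
Product: 5 tert-butyl{[(3S,6E)-8-chloro-3,7-dimethyloct-6-en-1-yl]oxy}dimethylsilane
Conditions: N-chlorosuccinimide, Me2S, CH2Cl2, −30 °C to 0 °C
Reagents that add atoms: N-chlorosuccinimide, O=C1CCC(=O)N1Cl
Why: Corey–Kim chlorination displaces the alkoxysulfonium ion of a primary allylic alcohol by SN2 attack of chloride, without allylic transposition or loss of the (E)-geometry; the silyl ether is inert.

Step 4
Reactants: 5 tert-butyl{[(3S,6E)-8-chloro-3,7-dimethyloct-6-en-1-yl]oxy}dimethylsilane; 6 β-cyclocitral
Product: 8 (3E,7S)-9-(tert-butyldimethylsilyloxy)-3,7-dimethyl-1-(2,6,6-trimethylcyclohex-1-en-1-yl)non-3-en-1-ol as both C1 epimers, via allylbarium chloride 7 (not isolated)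
Conditions: BaI2, lithium biphenylide (LiC12H10, 2 equiv), THF, rt; then 5, −78 °C; then 6, −78 °C; H2O
Reagents that add atoms: none
Why: Allylbarium reagents made at −78 °C keep their alkene geometry and add to aldehydes in a 1,2-sense through the unsubstituted α-carbon, giving the linear homoallylic alcohol with the C8=C9 (E)-alkene; the carbinol centre forms unselectively, which does not matter because it is oxidised next.

Step 5
Reactants: 8 (3E,7S)-9-(tert-butyldimethylsilyloxy)-3,7-dimethyl-1-(2,6,6-trimethylcyclohex-1-en-1-yl)non-3-en-1-ol
Product: 9 (3E,7S)-9-(tert-butyldimethylsilyloxy)-3,7-dimethyl-1-(2,6,6-trimethylcyclohex-1-en-1-yl)non-3-en-1-one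
Conditions: Dess–Martin periodinane, NaHCO3, CH2Cl2, 0 °C to rt
Reagents that add atoms: none
Why: Dess–Martin oxidation under buffered, non-basic conditions gives the β,γ-unsaturated ketone without moving the C8=C9 alkene into conjugation.

Step 6
Reactants: 9 (3E,7S)-9-(tert-butyldimethylsilyloxy)-3,7-dimethyl-1-(2,6,6-trimethylcyclohex-1-en-1-yl)non-3-en-1-one
Product: 10 (1S,3E,7S)-9-(tert-butyldimethylsilyloxy)-3,7-dimethyl-1-(2,6,6-trimethylcyclohex-1-en-1-yl)non-3-en-1-ol
Conditions: (R)-2-methyl-CBS-oxazaborolidine [(R)-1-methyl-3,3-diphenyltetrahydro-1H,3H-pyrrolo[1,2-c][1,3,2]oxazaborole] (0.5 equiv), BH3·SMe2, THF, −30 °C to 0 °C; MeOH, aq. work-up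
Reagents that add atoms: none
Why: CBS reduction; the trimethylcyclohexenyl group acts as the large and the allylic methylene as the small substituent, so the (R)-catalyst should deliver hydride to the face that gives the (S)-carbinol at C6; the silyl ether and both alkenes are inert to the borane complex at this temperature.

Step 7
Reactants: 10 (1S,3E,7S)-9-(tert-butyldimethylsilyloxy)-3,7-dimethyl-1-(2,6,6-trimethylcyclohex-1-en-1-yl)non-3-en-1-ol
Product: 11 (3S,6E,9S)-3,7-dimethyl-9-(2,6,6-trimethylcyclohex-1-en-1-yl)non-6-ene-1,9-diol
Conditions: Bu4NF, THF, 0 °C to rt
Reagents that add atoms: none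
Why: Fluoride desilylation frees the primary alcohol under non-acidic conditions that do not ionise the allylic carbinol at C6.

Step 8
Reactants: 11 (3S,6E,9S)-3,7-dimethyl-9-(2,6,6-trimethylcyclohex-1-en-1-yl)non-6-ene-1,9-diol
Product: 13 (3S,6E,9S)-9-hydroxy-3,7-dimethyl-9-(2,6,6-trimethylcyclohex-1-en-1-yl)non-6-enoic acid, via hydroxy aldehyde 12 (not isolated)
Conditions: TEMPO (2,2,6,6-tetramethylpiperidin-1-oxyl, cat.), PhI(OAc)2 (2.2 equiv), MeCN/pH 7 aqueous buffer, 0 °C to rt
Reagents that add atoms: water, O
Why: Oxoammonium oxidation discriminates strongly for the unhindered primary alcohol over the secondary carbinol buried beside the trimethylcyclohexenyl ring, and in water the aldehyde hydrate is oxidised on to the acid; this places C15 at the carboxyl level while C6 is still an alcohol, so no aldehyde has to be spared later.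

Step 9
Reactants: 13 (3S,6E,9S)-9-hydroxy-3,7-dimethyl-9-(2,6,6-trimethylcyclohex-1-en-1-yl)non-6-enoic acid
Product: 16 (3S,6S)-6-[(1R,2S)-2-formyl-1,3,3-trimethylcyclohexyl]-3,7-dimethyloct-7-enoic acid, via dipotassium alkoxide carboxylate 14 (not isolated), via dipotassium enolate carboxylate 15 (not isolated)
Conditions: KH (3.5 equiv), 18-crown-6 (2.5 equiv), THF, 0 °C to rt; then AcOH, THF, −78 °C
Reagents that add atoms: none
Why: Anionic oxy-Cope rearrangement through a chair in which the (E)-alkene places C11 equatorial and the oxido group is equatorial to avoid a 1,3-diaxial contact with the C10 methyl, so the (6S) centre is transferred to (9S,10R) while the carboxylate is an inert spectator. Kinetic protonation of the enolate at C5 from the α face, anti to the axial methyl groups on C4 and C10, should give the equatorial formyl group trans to the C9 branch (5S).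

Step 10
Reactants: 16 (3S,6S)-6-[(1R,2S)-2-formyl-1,3,3-trimethylcyclohexyl]-3,7-dimethyloct-7-enoic acid
Product: 17 methyl (3S,6S)-6-[(1R,2S)-2-formyl-1,3,3-trimethylcyclohexyl]-3,7-dimethyloct-7-enoate
Conditions: Me3SiCHN2, toluene/MeOH (4:1), 0 °C
Reagents that add atoms: (trimethylsilyl)diazomethane, C[Si](C)(C)C=[N+]=[N-]
Why: Methylation of the acid with the diazoalkane is neutral, so C5 next to the formyl group is not epimerised, and the hindered aldehyde does not react without a Lewis acid.

Step 11
Reactants: 17 methyl (3S,6S)-6-[(1R,2S)-2-formyl-1,3,3-trimethylcyclohexyl]-3,7-dimethyloct-7-enoate; 3 tert-butyl hydroperoxide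
Product: 18 methyl 8α-(tert-butylperoxy)-6-oxolabdan-15-oate
Conditions: FeCl2 (10 mol%), 3 (4 equiv, anhydrous in decane, added slowly), MeCN (0.02 M), 60 °C, argon
Reagents that add atoms: none
Why: Proposed new method: divalent iron cleaves 3 to the tert-butoxyl radical, which abstracts the weak formyl C–H of 17; the nucleophilic C6 acyl radical adds to the unsubstituted terminus C7 of the isopropenyl group, and the transient tertiary C8 radical cross-couples with the persistent tert-butylperoxyl radical that trivalent iron generates from a second molecule of 3 (C6–C7 and C8–O formed, tert-butanol and water as by-products). The closest known reaction types are the iron-catalysed intermolecular three-component acylation–peroxidation of alkenes with aldehydes and 3, and the 6-endo cyclisation of acyl radicals onto 1,1-disubstituted alkenes; their combination in one intramolecular, oxygen-terminated event has no direct counterpart. Ring B closes in the 6-endo-trig mode through a chair in which the C5–C6 and C9–C8 bonds are both equatorial on ring A, which is why the trans relationship of the formyl group and the C9 branch in 17 matters. The 5-exo alternative would have to attack the fully substituted C8, and any 5-exo adduct can ring-expand by acyl migration to the same C8 radical. The new stereocentre C8 is set by approach of the bulky peroxyl partner from the α (equatorial) face, anti to the axial C10 methyl that shields the β face, which leaves C17 axial. The step needs hydrogen abstraction at the formyl group and not at allylic or tertiary C–H bonds (the aldehyde C–H is the weakest and is polarity-matched), ring closure faster than loss of CO (C5 is secondary, the alkene is held close, the temperature is moderate), and closure faster than coupling of the acyl radical with peroxyl or iron (dilution and slow addition of 3). C5, C9, C10 and C13 are spectators, and no acid or base is present that could epimerise C5.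

Step 12
Reactants: 18 methyl 8α-(tert-butylperoxy)-6-oxolabdan-15-oate
Product: 19 methyl 8α-(tert-butylperoxy)-6β-hydroxylabdan-15-oate
Conditions: NaBH4, CeCl3·7H2O, MeOH, −20 °C
Reagents that add atoms: none
Why: Luche-type borohydride reduction; the β face of C6 is screened by the axial methyl groups on C4, C10 and C8, so hydride should arrive from the α face and give the axial 6β-alcohol. The dialkyl peroxide and the ester are not reduced, and the cerium salt keeps the medium from enolising the β-peroxy ketone.

Step 13
Reactants: 19 methyl 8α-(tert-butylperoxy)-6β-hydroxylabdan-15-oate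
Product: 20 methyl 6β-acetoxy-8α-(tert-butylperoxy)labdan-15-oate
Conditions: Ac2O, 4-(dimethylamino)pyridine (cat.), pyridine, 40 °C
Reagents that add atoms: acetic anhydride, CC(=O)OC(C)=O
Why: Nucleophile-catalysed acylation of the hindered axial alcohol; because the C8 oxygen is still a peroxide there is no second hydroxyl to compete, so forcing conditions can be used, and the di-tertiary peroxide is thermally stable at this temperature.

Step 14
Reactants: 20 methyl 6β-acetoxy-8α-(tert-butylperoxy)labdan-15-oate
Product: 21 methyl 6β-acetoxy-8α-hydroxylabdan-15-oate (target, CNP0113148.1)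
Conditions: Zn dust, AcOH/THF, rt to 40 °C
Reagents that add atoms: none
Why: Dissolving-metal reduction cleaves the O–O bond only, so the C8–O bond and its α configuration are retained; the acetate and ester survive acetic acid, and the anti 1,3-arrangement of the acetate and the new hydroxyl prevents acyl migration.

Compound list

1 | (S)-citronellol, (3S)-3,7-dimethyloct-6-en-1-ol | OCC[C@@H](C)CCC=C(C)C | starting material
2 | tert-butyl{[(3S)-3,7-dimethyloct-6-en-1-yl]oxy}dimethylsilane | CC(C)(C)[Si](C)(C)OCC[C@@H](C)CCC=C(C)C | intermediate
3 | tert-butyl hydroperoxide | CC(C)(C)OO | starting material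
4 | (2E,6S)-8-(tert-butyldimethylsilyloxy)-2,6-dimethyloct-2-en-1-ol | CC(C)(C)[Si](C)(C)OCC[C@@H](C)CC/C=C(\C)CO | intermediate
5 | tert-butyl{[(3S,6E)-8-chloro-3,7-dimethyloct-6-en-1-yl]oxy}dimethylsilane | CC(C)(C)[Si](C)(C)OCC[C@@H](C)CC/C=C(\C)CCl | intermediate
6 | β-cyclocitral, 2,6,6-trimethylcyclohex-1-ene-1-carbaldehyde | CC1=C(C=O)C(C)(C)CCC1 | starting material
7 | allylbarium chloride, [(2E,6S)-8-(tert-butyldimethylsilyloxy)-2,6-dimethyloct-2-en-1-yl]barium chloride (not isolated) | CC(C)(C)[Si](C)(C)OCC[C@@H](C)CC/C=C(\C)C[Ba]Cl | intermediate
8 | (3E,7S)-9-(tert-butyldimethylsilyloxy)-3,7-dimethyl-1-(2,6,6-trimethylcyclohex-1-en-1-yl)non-3-en-1-ol, both C1 epimers | CC(C)(C)[Si](C)(C)OCC[C@@H](C)CC/C=C(\C)CC(O)C1=C(C)CCCC1(C)C | intermediate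
9 | (3E,7S)-9-(tert-butyldimethylsilyloxy)-3,7-dimethyl-1-(2,6,6-trimethylcyclohex-1-en-1-yl)non-3-en-1-one | CC(C)(C)[Si](C)(C)OCC[C@@H](C)CC/C=C(\C)CC(=O)C1=C(C)CCCC1(C)C | intermediate
10 | (1S,3E,7S)-9-(tert-butyldimethylsilyloxy)-3,7-dimethyl-1-(2,6,6-trimethylcyclohex-1-en-1-yl)non-3-en-1-ol | CC(C)(C)[Si](C)(C)OCC[C@@H](C)CC/C=C(\C)C[C@H](O)C1=C(C)CCCC1(C)C | intermediate
11 | (3S,6E,9S)-3,7-dimethyl-9-(2,6,6-trimethylcyclohex-1-en-1-yl)non-6-ene-1,9-diol | OCC[C@@H](C)CC/C=C(\C)C[C@H](O)C1=C(C)CCCC1(C)C | intermediate
12 | hydroxy aldehyde, (3S,6E,9S)-9-hydroxy-3,7-dimethyl-9-(2,6,6-trimethylcyclohex-1-en-1-yl)non-6-enal (not isolated) | O=CC[C@@H](C)CC/C=C(\C)C[C@H](O)C1=C(C)CCCC1(C)C | intermediate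
13 | (3S,6E,9S)-9-hydroxy-3,7-dimethyl-9-(2,6,6-trimethylcyclohex-1-en-1-yl)non-6-enoic acid | OC(=O)C[C@@H](C)CC/C=C(\C)C[C@H](O)C1=C(C)CCCC1(C)C | intermediate
14 | dipotassium alkoxide carboxylate of 13 (not isolated) | [K+].[K+].[O-]C(=O)C[C@@H](C)CC/C=C(\C)C[C@H]([O-])C1=C(C)CCCC1(C)C | intermediate
15 | dipotassium enolate carboxylate, (E)-enolate of 16 with oxygen cis to C4 (not isolated) | [K+].[K+].[O-]C(=O)C[C@@H](C)CC[C@@H](C(C)=C)[C@@]1(C)CCCC(C)(C)/C1=C\[O-] | intermediate
16 | (3S,6S)-6-[(1R,2S)-2-formyl-1,3,3-trimethylcyclohexyl]-3,7-dimethyloct-7-enoic acid | OC(=O)C[C@@H](C)CC[C@@H](C(C)=C)[C@@]1(C)CCCC(C)(C)[C@@H]1C=O | intermediate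
17 | methyl (3S,6S)-6-[(1R,2S)-2-formyl-1,3,3-trimethylcyclohexyl]-3,7-dimethyloct-7-enoate | COC(=O)C[C@@H](C)CC[C@@H](C(C)=C)[C@@]1(C)CCCC(C)(C)[C@@H]1C=O | intermediate
18 | methyl 8α-(tert-butylperoxy)-6-oxolabdan-15-oate | COC(=O)C[C@@H](C)CC[C@@H]1[C@@]2(C)CCCC(C)(C)[C@@H]2C(=O)C[C@@]1(C)OOC(C)(C)C | intermediate
19 | methyl 8α-(tert-butylperoxy)-6β-hydroxylabdan-15-oate | COC(=O)C[C@@H](C)CC[C@@H]1[C@@]2(C)CCCC(C)(C)[C@@H]2[C@H](O)C[C@@]1(C)OOC(C)(C)C | intermediate
20 | methyl 6β-acetoxy-8α-(tert-butylperoxy)labdan-15-oate | COC(=O)C[C@@H](C)CC[C@@H]1[C@@]2(C)CCCC(C)(C)[C@@H]2[C@H](OC(C)=O)C[C@@]1(C)OOC(C)(C)C | intermediate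
21 | methyl 6β-acetoxy-8α-hydroxylabdan-15-oate (CNP0113148.1) | COC(=O)C[C@@H](C)CC[C@@H]1[C@@]2(C)CCCC(C)(C)[C@@H]2[C@H](OC(C)=O)C[C@@]1(C)O | target

Total step count: 14. Longest linear sequence: 14 steps (from 1; 6 enters at step 4, 3 at steps 2 and 11).

Steps least certain to work

**Step 11 (key step).** The most likely failures are loss of CO from the acyl radical before ring closure, interception of the acyl radical by the peroxyl radical or by iron before it reaches C7, and poor facial selectivity in the capture at C8. Relief of strain at C5 speeds decarbonylation, the peroxyl radical is present in excess, and the planar C8 radical offers two faces that differ only through the C10 methyl.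

**Step 4.** The risk is loss of regiocontrol in the allylation (attack through the substituted γ-carbon) or loss of the (E)-geometry if the allylbarium equilibrates before it meets the very hindered aldehyde; the barium reagent is also awkward to prepare. The fallback runs from 5 to 9 and fixes the bond-forming carbon with a sulfone.
- PhSO2Na in DMF would give the allylic sulfone tert-butyl{[(3S,6E)-3,7-dimethyl-8-(phenylsulfonyl)oct-6-en-1-yl]oxy}dimethylsilane F1.
- Deprotonation with n-BuLi at −78 °C and addition to 6 would give the β-hydroxy sulfone F2 as a diastereomer mixture.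
- Dess–Martin oxidation would give the β-keto sulfone F3.
- SmI2 in THF/MeOH at −78 °C would remove the sulfonyl group and deliver 9.

**Step 6.** The risk is low enantioselectivity or slow reduction, because the ketone is flanked by a 2,6,6-trisubstituted cyclohexenyl group that may not behave as a clean large substituent. The fallback runs from 8 to 10 and replaces asymmetric reduction by resolution. The epimer mixture 8 would be esterified with (S)-2-methoxy-2-phenylacetic acid (DCC, 4-(dimethylamino)pyridine). The diastereomeric esters would be separated to give the (S)-2-methoxy-2-phenylacetate of the (1S)-alcohol F4, and K2CO3 in MeOH would release 10. The other ester can be cleaved and recycled through 9.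

**Step 9.** The risks are fragmentation of the hindered alkoxide into 6 and an allyl anion in competition with the 3,3-shift, incomplete chirality transfer if a boat or the axial-oxido chair takes part, and protonation at C5 from the wrong face. The fallback runs from 13 to 17 and leaves the anionic manifold for a neutral silyloxy-Cope rearrangement, which cannot fragment through an alkoxide and tolerates the ester.
- Me3SiCHN2 would give methyl (3S,6E,9S)-9-hydroxy-3,7-dimethyl-9-(2,6,6-trimethylcyclohex-1-en-1-yl)non-6-enoate F5.
- Me3SiCl and imidazole would give its trimethylsilyl ether F6.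
- Heating in degassed decalin in base-washed glass (about 220 °C) would give the silyl enol ether F7.
- Cold aqueous citric acid would hydrolyse F7 with protonation at C5 from the α face and deliver 17.

**Step 14.** The risk is sluggish electron transfer to an unactivated di-tertiary dialkyl peroxide, with acid-promoted loss of the tertiary C8 oxygen on prolonged heating. The fallback runs from 18 to 21 and cleaves the peroxide while the C6 ketone still activates it.
- Zn in AcOH on 18 would give methyl 8α-hydroxy-6-oxolabdan-15-oate F8.
- NaBH4 with CeCl3·7H2O would give methyl 6β,8α-dihydroxylabdan-15-oate F9.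
- Ac2O in pyridine at room temperature would acetylate the secondary alcohol selectively and give 21.

## Further compounds

F1 | step 4 | tert-butyl{[(3S,6E)-3,7-dimethyl-8-(phenylsulfonyl)oct-6-en-1-yl]oxy}dimethylsilane | CC(C)(C)[Si](C)(C)OCC[C@@H](C)CC/C=C(\C)CS(=O)(=O)c1ccccc1
F2 | step 4 | (3E,7S)-9-(tert-butyldimethylsilyloxy)-3,7-dimethyl-2-(phenylsulfonyl)-1-(2,6,6-trimethylcyclohex-1-en-1-yl)non-3-en-1-ol, diastereomer mixture | CC(C)(C)[Si](C)(C)OCC[C@@H](C)CC/C=C(\C)C(C(O)C1=C(C)CCCC1(C)C)S(=O)(=O)c1ccccc1
F3 | step 4 | (3E,7S)-9-(tert-butyldimethylsilyloxy)-3,7-dimethyl-2-(phenylsulfonyl)-1-(2,6,6-trimethylcyclohex-1-en-1-yl)non-3-en-1-one | CC(C)(C)[Si](C)(C)OCC[C@@H](C)CC/C=C(\C)C(C(=O)C1=C(C)CCCC1(C)C)S(=O)(=O)c1ccccc1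
F4 | step 6 | (1S,3E,7S)-9-(tert-butyldimethylsilyloxy)-3,7-dimethyl-1-(2,6,6-trimethylcyclohex-1-en-1-yl)non-3-en-1-yl (S)-2-methoxy-2-phenylacetate | CC(C)(C)[Si](C)(C)OCC[C@@H](C)CC/C=C(\C)C[C@H](OC(=O)[C@@H](OC)c1ccccc1)C1=C(C)CCCC1(C)C
F5 | step 9 | methyl (3S,6E,9S)-9-hydroxy-3,7-dimethyl-9-(2,6,6-trimethylcyclohex-1-en-1-yl)non-6-enoate | COC(=O)C[C@@H](C)CC/C=C(\C)C[C@H](O)C1=C(C)CCCC1(C)C
F6 | step 9 | methyl (3S,6E,9S)-3,7-dimethyl-9-(2,6,6-trimethylcyclohex-1-en-1-yl)-9-(trimethylsilyloxy)non-6-enoate | COC(=O)C[C@@H](C)CC/C=C(\C)C[C@H](O[Si](C)(C)C)C1=C(C)CCCC1(C)C
F7 | step 9 | methyl (3S,6S)-3,7-dimethyl-6-{(1R)-1,3,3-trimethyl-2-[(E)-(trimethylsilyloxy)methylidene]cyclohexyl}oct-7-enoate | COC(=O)C[C@@H](C)CC[C@@H](C(C)=C)[C@@]1(C)CCCC(C)(C)/C1=C\O[Si](C)(C)C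
F8 | step 14 | methyl 8α-hydroxy-6-oxolabdan-15-oate | COC(=O)C[C@@H](C)CC[C@@H]1[C@@]2(C)CCCC(C)(C)[C@@H]2C(=O)C[C@@]1(C)O
F9 | step 14 | methyl 6β,8α-dihydroxylabdan-15-oate | COC(=O)C[C@@H](C)CC[C@@H]1[C@@]2(C)CCCC(C)(C)[C@@H]2[C@H](O)C[C@@]1(C)O
A1 | alternative 1 | 6-(tert-butyldimethylsilyloxy)-12,13,14,15,16-pentanorlabd-6-en-11-al (5α-H, 8β-methyl, 9β-formyl) | O=C[C@@H]1[C@@]2(C)CCCC(C)(C)[C@@H]2C(O[Si](C)(C)C(C)(C)C)=C[C@@H]1C
A2 | alternative 1 | (2E,8Z,10E)-9-(tert-butyldimethylsilyloxy)-3,7,7-trimethyldodeca-2,8,10-trienal | O=C/C=C(\C)CCCC(C)(C)/C=C(O[Si](C)(C)C(C)(C)C)/C=C/C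
A3 | alternative 2 | 3α-hydroxy-4,4,10-trimethyl-trans-decalin-6,8-dione (labdane numbering) | O=C1C[C@@]2(C)CC[C@@H](O)C(C)(C)[C@@H]2C(=O)C1
A4 | alternative 2 | (R)-2-[2-(3,5-dimethoxy-1-methylcyclohexa-2,5-dien-1-yl)ethyl]-3,3-dimethyloxirane | COC1=CC(C)(CC[C@H]2OC2(C)C)C=C(OC)C1
A5 | alternative 3 | methyl 6β-acetoxylabda-8(17),11E-dien-15-oate | COC(=O)C[C@@H](C)/C=C/[C@@H]1[C@@]2(C)CCCC(C)(C)[C@@H]2[C@H](OC(C)=O)CC1=C
A6 | alternative 3 | methyl 6β-acetoxy-8,9-secolabd-9(11)E-en-8(17)-yn-15-oate | COC(=O)C[C@@H](C)C/C=C/[C@@]1(C)CCCC(C)(C)[C@@H]1[C@H](OC(C)=O)CC#C
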